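**Strategy**

The decalin is built in one step from a lactone-tethered triene. Ring B (the ring with the arylmethyl-bearing quaternary carbon and the CH–CH3 carbon) is read as a Diels–Alder cyclohexene in which these two carbons are the enol ether double bond. An intramolecular Diels–Alder reaction of a 2-silyloxy diene with an isopropenyl group forms the ring-fusion bond (ring-fusion CH to the methyl-bearing quaternary carbon) and the opposite CH2–CH2 bond of ring B; ring A (isopropylidene/propanoic acid ring) closes as the tether. The precursor is a trans-5,6-disubstituted δ-lactone that masks the ring A ketone and the acid and fixes the facial course.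

Key step: step 8

Remark: (R)-TRIP is assumed to deliver the allyl unit to the Re face of the aliphatic aldehyde, as with simple aldehydes; if the sense were opposite, (S)-TRIP would be used. In the names below, β is the face of the angular methyl group; tricyclic lactones carry benzo[f]chromene locants and decalins carry naphthalene locants.

**Route**

Step 1
Reactants: 1 3-methylbut-2-enal; 2 methyl (triphenylphosphoranylidene)acetate
Product: 3 methyl (2E)-5-methylhexa-2,4-dienoate
Conditions: CH2Cl2, 25 °C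
Reagents that add atoms: none
Why: Wittig olefination with a stabilised ylide should give the (2E)-enoate selectively.

Step 2
Reactants: 3 methyl (2E)-5-methylhexa-2,4-dienoate
Product: 5 methyl (3E)-5-methylhexa-3,5-dienoate, via lithium trienolate 4 (not isolated)
Conditions: LiN(iPr)2, DMPU, THF, −78 °C; then AcOH, −78 °C
Reagents that add atoms: none
Why: Deconjugative protonation: removal of an ε-hydrogen gives the extended enolate, and kinetic α-protonation should leave the (3E)-3,5-diene.

Step 3
Reactants: 5 methyl (3E)-5-methylhexa-3,5-dienoate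
Product: 6 methyl (4Z)-5-methyl-6-(4,4,5,5-tetramethyl-1,3,2-dioxaborolan-2-yl)hex-4-enoate
Conditions: Ni(cod)2 (2.5 mol %), PCy3 (2.5 mol %), toluene, 25 °C
Reagents that add atoms: pinacolborane, B1OC(C)(C)C(C)(C)O1
Why: Nickel-catalysed 1,4-hydroboration of a 1,3-diene through an s-cis diene complex should put boron on the terminal CH2 and hydrogen on the ester-side terminus, so that CH2B and the ester chain end up cis (Z) on the new trisubstituted double bond.

Step 4
Reactants: 7 pent-4-enal; 8 3-(triphenylphosphoranylidene)butan-2-one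
Product: 9 (3E)-3-methylocta-3,7-dien-2-one
Conditions: toluene, 100 °C
Reagents that add atoms: none
Why: Wittig olefination with a stabilised acyl ylide should give the (E)-trisubstituted enone.

Step 5
Reactants: 9 (3E)-3-methylocta-3,7-dien-2-one
Product: 11 (4E)-5-methyl-6-oxohept-4-enal, via ozonide 10 (not isolated)
Conditions: O3, CH2Cl2, −78 °C, stopped at the first blue colour; then PPh3, −78 → 25 °C
Reagents that add atoms: ozone, [O-][O+]=O
Why: Ozonolysis with reductive work-up should cleave only the electron-rich terminal alkene, the enone double bond being deactivated.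

Step 6
Reactants: 6 methyl (4Z)-5-methyl-6-(pinacolboryl)hex-4-enoate; 11 (4E)-5-methyl-6-oxohept-4-enal
Product: 13 (5S,6S)-6-[(3E)-4-methyl-5-oxohex-3-en-1-yl]-5-(prop-1-en-2-yl)oxan-2-one, via boronate ester 12 (not isolated)
Conditions: (R)-TRIP (5 mol %), toluene, −30 → 0 °C; then TsOH·H2O (cat.), 25 °C
Reagents that add atoms: none
Why: Chiral Brønsted acid catalysed allylboration through a closed chair transition state: the (Z)-boronate should give the syn adduct and (R)-TRIP the Re-face addition, setting (4S,5S), and the δ-hydroxy ester then closes to the trans-5,6-disubstituted lactone by acid-catalysed lactonisation.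

Step 7
Reactants: 13 (5S,6S)-6-[(3E)-4-methyl-5-oxohex-3-en-1-yl]-5-(prop-1-en-2-yl)oxan-2-one
Product: 14 (5S,6S)-6-[(3E)-5-(tert-butyldimethylsilyloxy)-4-methylhexa-3,5-dien-1-yl]-5-(prop-1-en-2-yl)oxan-2-one
Conditions: TBSOTf (1.1 equiv), Et3N, CH2Cl2, 0 °C
Reagents that add atoms: tert-butyldimethylsilyl trifluoromethanesulfonate, CC(C)(C)[Si](C)(C)OS(=O)(=O)C(F)(F)F
Why: Kinetic enolisation of the methyl ketone (silyl enol ether formation) should give the cross-conjugated 2-silyloxy diene with the E double bond untouched, the lactone being much slower to enolise.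

Step 8
Reactants: 14 (5S,6S)-6-[(3E)-5-(tert-butyldimethylsilyloxy)-4-methylhexa-3,5-dien-1-yl]-5-(prop-1-en-2-yl)oxan-2-one
Product: 15 8-(tert-butyldimethylsilyloxy)-7,10a-dimethyl-1,2,4a,5,6,6a,9,10,10a,10b-decahydro-3H-benzo[f]chromen-3-one (4a-H β, 10b-H α, 6a-H α, 10a-CH3 β; both ring fusions trans)
Conditions: toluene (0.01 M), BHT (cat.), sealed tube, 200 °C
Reagents that add atoms: none
Why: Concerted thermal [4+2] cycloaddition (type 1 intramolecular Diels–Alder reaction) of the electron-rich 2-silyloxy diene with the unactivated isopropenyl group; the closest known reaction type is the thermal cyclisation of 1,3,9-decatrienes carrying 2-silyloxy dienes to octalone silyl enol ethers. Ring B closes as the cyclohexene of the cycloaddition (diene termini to the two alkene carbons), and ring A closes as the six-membered tether ring in the fused mode, its four tether atoms in a chair. The two new ring-fusion stereocentres (the CH and the methyl-bearing quaternary carbon) are controlled by the lactone: its trans-diequatorial bonds allow only one tether chair, so the diene reaches only one face of the isopropenyl group, and the anti arrangement puts the angular methyl trans to the ring-fusion hydrogen and anti to the hydrogen on the adjacent lactone carbon. The step needs anti (trans-fused) over syn (cis-fused) selectivity; the methyl on the diene carbon next to the tether acts as a steric directing group, because it clashes with the axial tether hydrogens when the diene is axial in the syn transition state. Regiochemistry is fixed by the tether length, and the silyl enol ether that results marks the carbon for the later benzylation.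

Step 9
Reactants: 16 2-hydroxy-3-methylbenzoic acid
Product: 18 2,5-dihydroxy-3-methylbenzoic acid, via aryl sulfate 17 (not isolated)
Conditions: K2S2O8, NaOH, H2O, 0 → 20 °C; then HCl, 90 °C
Reagents that add atoms: potassium peroxodisulfate, [K+].[K+].[O-]S(=O)(=O)OOS(=O)(=O)[O-]
Why: Elbs persulfate oxidation hydroxylates a phenol para to its hydroxyl group via the aryl sulfate, the para position being free.

Step 10
Reactants: 18 2,5-dihydroxy-3-methylbenzoic acid
Product: 19 benzyl 2,5-bis(benzyloxy)-3-methylbenzoate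
Conditions: BnBr (3.3 equiv), K2CO3, DMF, 60 °C
Reagents that add atoms: benzyl bromide, BrCc1ccccc1
Why: Williamson ether synthesis and carboxylate alkylation should benzylate both phenols and the acid.

Step 11
Reactants: 19 benzyl 2,5-bis(benzyloxy)-3-methylbenzoate
Product: 20 [2,5-bis(benzyloxy)-3-methylphenyl]methanol
Conditions: LiAlH4, THF, 0 °C
Reagents that add atoms: none
Why: Hydride reduction of the ester gives the benzylic alcohol.

Step 12
Reactants: 20 [2,5-bis(benzyloxy)-3-methylphenyl]methanol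
Product: 21 1,4-bis(benzyloxy)-2-(bromomethyl)-6-methylbenzene
Conditions: PBr3, Et2O, 0 °C
Reagents that add atoms: phosphorus tribromide, BrP(Br)Br
Why: The benzylic alcohol is converted into the bromide by SN2 displacement of its phosphite ester.

Step 13
Reactants: 15 tricyclic lactone silyl enol ether; 21 1,4-bis(benzyloxy)-2-(bromomethyl)-6-methylbenzene
Product: 23 7-{[2,5-bis(benzyloxy)-3-methylphenyl]methyl}-7,10a-dimethylperhydrobenzo[f]chromene-3,8-dione (7-arylmethyl α, 7-CH3 β, other centres as in 15), via ammonium enolate 22 (not isolated)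
Conditions: BnMe3NF (anhydrous), 4 Å molecular sieves, THF, −20 → 25 °C
Reagents that add atoms: none
Why: Fluoride-induced desilylation gives the regiodefined tetrasubstituted ammonium enolate, whose C-benzylation (regiospecific enolate alkylation) should occur on the face opposite the axial angular methyl, placing the arylmethyl group trans to it.

Step 14
Reactants: 23 benzylated keto lactone
Product: 24 7-{[2,5-bis(benzyloxy)-3-methylphenyl]methyl}-7,10a-dimethyl-8-methylideneperhydrobenzo[f]chromen-3-one
Conditions: Zn, CH2Br2, TiCl4, THF/CH2Cl2, 0 → 25 °C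
Reagents that add atoms: dibromomethane, BrCBr
Why: Takai–Lombardo methylenation is chemoselective for the hindered ketone over the lactone and is not basic.

Step 15
Reactants: 24 methylidene lactone
Product: 26 3-{5-[(2,5-bis(benzyloxy)-3-methylphenyl)methyl]-5,8a-dimethyl-6-methylidene-2-oxodecahydronaphthalen-1-yl}propanoic acid (1-H α, 4a-H α, 5-arylmethyl α, 5-CH3 β, 8a-CH3 β), via lithium hydroxy carboxylate 25 (not isolated)
Conditions: LiOH·H2O, THF/H2O, 25 °C; evaporation; IBX, DMSO, 25 °C; then dilute HCl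
Reagents that add atoms: lithium hydroxide, [Li+].[OH-]
Why: Saponification opens the lactone to the δ-hydroxy carboxylate, which is oxidised under non-acidic conditions (hypervalent iodine oxidation) before it can relactonise; the chain on the α-carbon already sits in the more stable equatorial position.

Step 16
Reactants: 26 keto acid
Product: 28 spiro β-lactone 3-{5-[(2,5-bis(benzyloxy)-3-methylphenyl)methyl]-3',3',5,8a-tetramethyl-6-methylidene-4'-oxospiro[decahydronaphthalene-2,2'-oxetan]-1-yl}propanoic acid (lactone oxygen axial, β), via lithium aldolate 27 (not isolated)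
Conditions: S-phenyl 2-methylpropanethioate (3 equiv), LiN(iPr)2 (3.2 equiv), THF, −78 → 0 °C; then dilute HCl
Reagents that add atoms: S-phenyl 2-methylpropanethioate, CC(C)C(=O)Sc1ccccc1
Why: Addition of a thiol ester enolate to the ketone gives an aldolate that closes to the β-lactone with loss of thiophenoxide (aldol–lactonisation); the enolate should approach equatorially, away from the axial angular methyl, and the spiro centre is lost in the next step.

Step 17
Reactants: 28 spiro β-lactone
Product: 29 3-{5-[(2,5-bis(benzyloxy)-3-methylphenyl)methyl]-5,8a-dimethyl-6-methylidene-2-(propan-2-ylidene)decahydronaphthalen-1-yl}propanoic acid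
Conditions: silica gel, toluene, 110 °C
Reagents that add atoms: none
Why: Thermal [2+2] cycloreversion (decarboxylation) of the β-lactone should give the tetrasubstituted isopropylidene alkene without moving the double bond.

Step 18
Reactants: 29 isopropylidene acid
Product: 30 3-{5-[(2,5-dihydroxy-3-methylphenyl)methyl]-5,6,8a-trimethyl-2-(propan-2-ylidene)decahydronaphthalen-1-yl}propanoic acid (6-CH3 β)
Conditions: H2 (1 atm), 10% Pd/C, EtOAc, 25 °C, then kept under argon
Reagents that add atoms: none
Why: Heterogeneous hydrogenation should reduce the 1,1-disubstituted exocyclic alkene from the face opposite the two axial methyl groups to give the equatorial secondary methyl, cleave both benzyl ethers by hydrogenolysis, and leave the hindered tetrasubstituted alkene.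

Step 19
Reactants: 30 hydroquinone acid
Product: 31 target, 3-{5-[(5-acetoxy-2-hydroxy-3-methylphenyl)methyl]-5,6,8a-trimethyl-2-(propan-2-ylidene)decahydronaphthalen-1-yl}propanoic acid
Conditions: Ac2O (1.2 equiv), pyridine, CH2Cl2, 0 °C; then aqueous NaHCO3, then dilute HCl
Reagents that add atoms: acetic anhydride, CC(=O)OC(C)=O
Why: Acylation should take place at the unhindered phenol only, because the other hydroxyl is flanked by the methyl and the neopentyl-type arylmethyl group, and any mixed anhydride of the acid is hydrolysed on work-up.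

**Compound list**

1 | 3-methylbut-2-enal | CC(C)=CC=O | starting material
2 | methyl (triphenylphosphoranylidene)acetate | COC(=O)C=P(c1ccccc1)(c1ccccc1)c1ccccc1 | starting material
3 | methyl (2E)-5-methylhexa-2,4-dienoate | COC(=O)/C=C/C=C(C)C | intermediate
4 | lithium (3E)-1-methoxy-5-methylhexa-1,3,5-trien-1-olate | [Li+].COC([O-])=C/C=C/C(C)=C | intermediate
5 | methyl (3E)-5-methylhexa-3,5-dienoate | COC(=O)C/C=C/C(C)=C | intermediate
6 | methyl (4Z)-5-methyl-6-(4,4,5,5-tetramethyl-1,3,2-dioxaborolan-2-yl)hex-4-enoate | COC(=O)CC/C=C(\CB1OC(C)(C)C(C)(C)O1)C | intermediate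
7 | pent-4-enal | C=CCCC=O | starting material
8 | 3-(triphenylphosphoranylidene)butan-2-one | CC(=O)C(C)=P(c1ccccc1)(c1ccccc1)c1ccccc1 | starting material
9 | (3E)-3-methylocta-3,7-dien-2-one | CC(=O)/C(C)=C/CCC=C | intermediate
10 | 3-[(3E)-4-methyl-5-oxohex-3-en-1-yl]-1,2,4-trioxolane | CC(=O)/C(C)=C/CCC1OCOO1 | intermediate
11 | (4E)-5-methyl-6-oxohept-4-enal | CC(=O)/C(C)=C/CCC=O | intermediate
12 | methyl (4S,5S,8E)-9-methyl-10-oxo-4-(prop-1-en-2-yl)-5-[(4,4,5,5-tetramethyl-1,3,2-dioxaborolan-2-yl)oxy]undec-8-enoate | CC(=O)/C(C)=C/CC[C@H](OB1OC(C)(C)C(C)(C)O1)[C@@H](CCC(=O)OC)C(C)=C | intermediate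
13 | (5S,6S)-6-[(3E)-4-methyl-5-oxohex-3-en-1-yl]-5-(prop-1-en-2-yl)oxan-2-one | CC(=O)/C(C)=C/CC[C@@H]1OC(=O)CC[C@H]1C(C)=C | intermediate
14 | (5S,6S)-6-[(3E)-5-(tert-butyldimethylsilyloxy)-4-methylhexa-3,5-dien-1-yl]-5-(prop-1-en-2-yl)oxan-2-one | C=C(O[Si](C)(C)C(C)(C)C)/C(C)=C/CC[C@@H]1OC(=O)CC[C@H]1C(C)=C | intermediate
15 | 8-(tert-butyldimethylsilyloxy)-7,10a-dimethyl-1,2,4a,5,6,6a,9,10,10a,10b-decahydro-3H-benzo[f]chromen-3-one (4a-H β, 10b-H α, 6a-H α, 10a-CH3 β) | C1(O[Si](C)(C)C(C)(C)C)=C(C)[C@H]2CC[C@@H]3OC(=O)CC[C@H]3[C@]2(C)CC1 | intermediate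
16 | 2-hydroxy-3-methylbenzoic acid | Cc1cccc(C(=O)O)c1O | starting material
17 | potassium 3-carboxy-4-hydroxy-5-methylphenyl sulfate | Cc1cc(OS(=O)(=O)[O-])cc(C(=O)O)c1O.[K+] | intermediate
18 | 2,5-dihydroxy-3-methylbenzoic acid | Cc1cc(O)cc(C(=O)O)c1O | intermediate
19 | benzyl 2,5-bis(benzyloxy)-3-methylbenzoate | Cc1cc(OCc2ccccc2)cc(C(=O)OCc2ccccc2)c1OCc1ccccc1 | intermediate
20 | [2,5-bis(benzyloxy)-3-methylphenyl]methanol | Cc1cc(OCc2ccccc2)cc(CO)c1OCc1ccccc1 | intermediate
21 | 1,4-bis(benzyloxy)-2-(bromomethyl)-6-methylbenzene | Cc1cc(OCc2ccccc2)cc(CBr)c1OCc1ccccc1 | intermediate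
22 | benzyltrimethylammonium enolate of the desilylated tricyclic lactone 15 | C[N+](C)(C)Cc1ccccc1.[O-]C1=C(C)[C@H]2CC[C@@H]3OC(=O)CC[C@H]3[C@]2(C)CC1 | intermediate
23 | 7-{[2,5-bis(benzyloxy)-3-methylphenyl]methyl}-7,10a-dimethylperhydrobenzo[f]chromene-3,8-dione (7-arylmethyl α, 7-CH3 β, 4a-H β, 10b-H α, 6a-H α, 10a-CH3 β) | Cc1cc(OCc2ccccc2)cc(C[C@]2(C)[C@H]3CC[C@@H]4OC(=O)CC[C@H]4[C@]3(C)CCC2=O)c1OCc1ccccc1 | intermediate
24 | 7-{[2,5-bis(benzyloxy)-3-methylphenyl]methyl}-7,10a-dimethyl-8-methylideneperhydrobenzo[f]chromen-3-one (stereochemistry as in 23) | Cc1cc(OCc2ccccc2)cc(C[C@]2(C)[C@H]3CC[C@@H]4OC(=O)CC[C@H]4[C@]3(C)CCC2=C)c1OCc1ccccc1 | intermediate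
25 | lithium 3-{5-[(2,5-bis(benzyloxy)-3-methylphenyl)methyl]-2-hydroxy-5,8a-dimethyl-6-methylidenedecahydronaphthalen-1-yl}propanoate (2-OH α, equatorial) | Cc1cc(OCc2ccccc2)cc(C[C@]2(C)[C@H]3CC[C@H](O)[C@@H](CCC(=O)[O-])[C@]3(C)CCC2=C)c1OCc1ccccc1.[Li+] | intermediate
26 | 3-{5-[(2,5-bis(benzyloxy)-3-methylphenyl)methyl]-5,8a-dimethyl-6-methylidene-2-oxodecahydronaphthalen-1-yl}propanoic acid (1-H α, 4a-H α, 5-arylmethyl α, 5-CH3 β, 8a-CH3 β) | Cc1cc(OCc2ccccc2)cc(C[C@]2(C)[C@H]3CCC(=O)[C@@H](CCC(=O)O)[C@]3(C)CCC2=C)c1OCc1ccccc1 | intermediate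
27 | dilithium aldolate of 26 with S-phenyl 2-methylpropanethioate (2-oxide β, axial) | Cc1cc(OCc2ccccc2)cc(C[C@]2(C)[C@H]3CC[C@]([O-])(C(C)(C)C(=O)Sc4ccccc4)[C@@H](CCC(=O)[O-])[C@]3(C)CCC2=C)c1OCc1ccccc1.[Li+].[Li+] | intermediate
28 | 3-{5-[(2,5-bis(benzyloxy)-3-methylphenyl)methyl]-3',3',5,8a-tetramethyl-6-methylidene-4'-oxospiro[decahydronaphthalene-2,2'-oxetan]-1-yl}propanoic acid (lactone oxygen β, axial) | Cc1cc(OCc2ccccc2)cc(C[C@]2(C)[C@H]3CC[C@@]4(OC(=O)C4(C)C)[C@@H](CCC(=O)O)[C@]3(C)CCC2=C)c1OCc1ccccc1 | intermediate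
29 | 3-{5-[(2,5-bis(benzyloxy)-3-methylphenyl)methyl]-5,8a-dimethyl-6-methylidene-2-(propan-2-ylidene)decahydronaphthalen-1-yl}propanoic acid | Cc1cc(OCc2ccccc2)cc(C[C@]2(C)[C@H]3CCC(=C(C)C)[C@@H](CCC(=O)O)[C@]3(C)CCC2=C)c1OCc1ccccc1 | intermediate
30 | 3-{5-[(2,5-dihydroxy-3-methylphenyl)methyl]-5,6,8a-trimethyl-2-(propan-2-ylidene)decahydronaphthalen-1-yl}propanoic acid (6-CH3 β) | Cc1cc(O)cc(C[C@]2(C)[C@H]3CCC(=C(C)C)[C@@H](CCC(=O)O)[C@]3(C)CC[C@H]2C)c1O | intermediate
31 | 3-{5-[(5-acetoxy-2-hydroxy-3-methylphenyl)methyl]-5,6,8a-trimethyl-2-(propan-2-ylidene)decahydronaphthalen-1-yl}propanoic acid (1-H α, 4a-H α, 5-arylmethyl α, 5-CH3 β, 6-CH3 β, 8a-CH3 β) | CC(=O)Oc1cc(C)c(O)c(C[C@]2(C)[C@H]3CCC(=C(C)C)[C@@H](CCC(=O)O)[C@]3(C)CC[C@H]2C)c1 | target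

**Step count**

Total: 19 steps. Longest linear sequence: 13 steps (steps 1–3, 6–8 and 13–19).

**Steps most likely to fail**

Step 8. The cycloaddition may run partly through the syn (cis-fused) mode, and the unactivated alkene may react too slowly at a temperature the silyl dienol ether tolerates. The fallback sets out from 13 and comes back at 15. Allylic oxidation of the isopropenyl methyl (SeO2, t-BuOOH, CH2Cl2; then MnO2) would give 2-[(2S,3S)-2-[(3E)-4-methyl-5-oxohex-3-en-1-yl]-6-oxooxan-3-yl]prop-2-enal F1. Silylation (TBSOTf, Et3N) would give the silyloxy diene enal F2. Its dienophile is activated, and the formyl group, geminal to the tether, should take the endo position, which forces the tether anti and hence the trans ring fusion (Me2AlCl, CH2Cl2, −78 °C, or toluene, 60 °C). This gives the angular aldehyde 8-(tert-butyldimethylsilyloxy)-7-methyl-3-oxo-decahydrobenzo[f]chromene-10a-carbaldehyde F3. Condensation with tosylhydrazine would give the N-tosylhydrazone F4, and its reduction (catecholborane, then NaOAc, heat) would turn the formyl carbon into the angular methyl of 15.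

Step 6. The trisubstituted allylboronate may react with eroded syn selectivity or poor enantiofacial control. The fallback sets out from 6 and 11 and comes back at 13. Oxidation of 6 (NaBO3, THF/H2O) would give methyl (4Z)-6-hydroxy-5-methylhex-4-enoate F5, and CBr4/PPh3 the bromide methyl (4Z)-6-bromo-5-methylhex-4-enoate F6. A catalytic asymmetric Nozaki–Hiyama–Kishi allylation of 11 (CrCl2 cat., Mn, Me3SiCl, chiral bis(oxazolinyl)carbazole ligand, THF) is anti-selective whatever the alkene geometry and would give methyl (4S,5R,8E)-5-hydroxy-9-methyl-10-oxo-4-(prop-1-en-2-yl)undec-8-enoate F7. Saponification (LiOH) would give the hydroxy acid F8, and Mitsunobu lactonisation (PPh3, diisopropyl azodicarboxylate, toluene, high dilution) would close the ring with inversion at the carbinol carbon to give 13.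

Step 16. Enolisation of the hindered α-branched ketone may outrun addition of the bulky enolate. The fallback sets out from 26 and comes back at 29. Esterification (Me3SiCHN2, MeOH/toluene) would give the methyl ester of 26, F9. A crossed McMurry coupling with excess acetone (TiCl4, Zn, pyridine, THF, reflux; low-valent titanium) would give the isopropylidene methyl ester F10 directly, and LiOH (THF/H2O) would give 29.

Further compounds
F1 | step 8 | 2-[(2S,3S)-2-[(3E)-4-methyl-5-oxohex-3-en-1-yl]-6-oxooxan-3-yl]prop-2-enal | CC(=O)/C(C)=C/CC[C@@H]1OC(=O)CC[C@H]1C(=C)C=O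
F2 | step 8 | 2-[(2S,3S)-2-[(3E)-5-(tert-butyldimethylsilyloxy)-4-methylhexa-3,5-dien-1-yl]-6-oxooxan-3-yl]prop-2-enal | C=C(O[Si](C)(C)C(C)(C)C)/C(C)=C/CC[C@@H]1OC(=O)CC[C@H]1C(=C)C=O
F3 | step 8 | 8-(tert-butyldimethylsilyloxy)-7-methyl-3-oxo-1,2,4a,5,6,6a,9,10-octahydro-3H-benzo[f]chromene-10a(10bH)-carbaldehyde (stereochemistry as in 15) | C1(O[Si](C)(C)C(C)(C)C)=C(C)[C@H]2CC[C@@H]3OC(=O)CC[C@H]3[C@]2(C=O)CC1
F4 | step 8 | N-tosylhydrazone of F3 | C1(O[Si](C)(C)C(C)(C)C)=C(C)[C@H]2CC[C@@H]3OC(=O)CC[C@H]3[C@]2(/C=N/NS(=O)(=O)c4ccc(C)cc4)CC1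
F5 | step 6 | methyl (4Z)-6-hydroxy-5-methylhex-4-enoate | COC(=O)CC/C=C(\CO)C
F6 | step 6 | methyl (4Z)-6-bromo-5-methylhex-4-enoate | COC(=O)CC/C=C(\CBr)C
F7 | step 6 | methyl (4S,5R,8E)-5-hydroxy-9-methyl-10-oxo-4-(prop-1-en-2-yl)undec-8-enoate | CC(=O)/C(C)=C/CC[C@@H](O)[C@@H](CCC(=O)OC)C(C)=C
F8 | step 6 | (4S,5R,8E)-5-hydroxy-9-methyl-10-oxo-4-(prop-1-en-2-yl)undec-8-enoic acid | CC(=O)/C(C)=C/CC[C@@H](O)[C@@H](CCC(=O)O)C(C)=C
F9 | step 16 | methyl 3-{5-[(2,5-bis(benzyloxy)-3-methylphenyl)methyl]-5,8a-dimethyl-6-methylidene-2-oxodecahydronaphthalen-1-yl}propanoate | Cc1cc(OCc2ccccc2)cc(C[C@]2(C)[C@H]3CCC(=O)[C@@H](CCC(=O)OC)[C@]3(C)CCC2=C)c1OCc1ccccc1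
F10 | step 16 | methyl 3-{5-[(2,5-bis(benzyloxy)-3-methylphenyl)methyl]-5,8a-dimethyl-6-methylidene-2-(propan-2-ylidene)decahydronaphthalen-1-yl}propanoate | Cc1cc(OCc2ccccc2)cc(C[C@]2(C)[C@H]3CCC(=C(C)C)[C@@H](CCC(=O)OC)[C@]3(C)CCC2=C)c1OCc1ccccc1
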